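**Plan**
- Retrosynthesis: the 4'-O-silyl ether is removed last. The O1–C2 ether bond is cut to a phenol and a primary alcohol (Mitsunobu closure). The C2 carbinol is traced back to an aminal carbon, and the C3–C4 and O1–C2 bonds of ring C are then cut together in a retro hetero-Diels–Alder sense.
- Enabling feature: in ring C, O1–C8a–C4a–C4 is an oxa-diene hidden in ring A as an ortho-quinone methide, and C2–C3 with ring B on C3 is a two-carbon dienophile, used as an (E)-enecarbamate.
- Forward: ring A benzyl alcohol 8 (5 steps; prenyl introduced by lithiation between the two methoxy groups) and ring B enecarbamate 19 (5 steps; chromene by propargyl Claisen, then Doebner and Curtius) are made separately.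
- Ring C arises in the [4+2] step (aminal 21), is opened by hydrolysis and reduction to excise the nitrogen (diol 23), and is closed again by Mitsunobu etherification.
- Stereochemistry: the only stereocentre, C3 (R), is set in the cycloaddition by a chiral phosphoric acid; the aminal centre C2 is transient.

Key step: step 11

Remark on numbering: isoflavan numbering (O1, C2, C3, C4, C4a to C8a; ring B primed) is used throughout.
In step 11 whichever enantiomer of the phosphoric acid gives the (3R) adduct is taken; the sense of induction is to be checked on 21.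

**Step 1**
Reactants: 1 3,5-dimethoxyphenol
Product: 2 (3,5-dimethoxyphenoxy)triisopropylsilane
Conditions: TIPSCl, imidazole, DMF, rt
Reagents that add atoms: triisopropylsilyl chloride, CC(C)[Si](Cl)(C(C)C)C(C)C
Why: Imidazole-promoted silylation of the phenol is routine, and the bulky triisopropylsilyl ether neither directs lithiation nor migrates to carbon in the next step.

**Step 2**
Reactants: 2 (3,5-dimethoxyphenoxy)triisopropylsilane; 3 prenyl bromide (1-bromo-3-methylbut-2-ene)
Product: 5 [3,5-dimethoxy-4-(3-methylbut-2-en-1-yl)phenoxy]triisopropylsilane, via aryllithium 4 (not isolated)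
Conditions: n-BuLi, TMEDA, THF, 0 °C → rt; CuBr·SMe2 (10 mol %), then 3, −78 °C → rt
Reagents that add atoms: none
Why: Directed ortho-metalation takes place at the carbon flanked by both methoxy groups (the silyloxy group is a poor and hindered director), and the aryllithium, relayed through a catalytic arylcopper species, is allylated by prenyl bromide at its primary carbon (SN2).

**Step 3**
Reactants: 5 [3,5-dimethoxy-4-(3-methylbut-2-en-1-yl)phenoxy]triisopropylsilane
Product: 6 3,5-dimethoxy-4-(3-methylbut-2-en-1-yl)phenol
Conditions: Bu4NF, THF, 0 °C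
Reagents that add atoms: none
Why: Fluoride-mediated cleavage of the aryl silyl ether frees the phenol needed to direct the formylation and leaves the prenyl alkene untouched.

**Step 4**
Reactants: 6 3,5-dimethoxy-4-(3-methylbut-2-en-1-yl)phenol
Product: 7 6-hydroxy-2,4-dimethoxy-3-(3-methylbut-2-en-1-yl)benzaldehyde
Conditions: MgCl2, Et3N, (CH2O)n, MeCN, 80 °C
Reagents that add atoms: formaldehyde (as paraformaldehyde), C=O
Why: The magnesium phenoxide-directed ortho-formylation (Casnati–Skattebøl reaction) functionalises only a position ortho to the hydroxyl, and the two ortho positions of 6 are equivalent by symmetry, so a single aldehyde should result.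

**Step 5**
Reactants: 7 6-hydroxy-2,4-dimethoxy-3-(3-methylbut-2-en-1-yl)benzaldehyde
Product: 8 2-(hydroxymethyl)-3,5-dimethoxy-4-(3-methylbut-2-en-1-yl)phenol
Conditions: NaBH4, THF/MeOH, 0 °C; pH 7 buffer work-up, used without storage
Reagents that add atoms: none
Why: Borohydride reduction of the salicylaldehyde gives the ortho-hydroxybenzyl alcohol, and low temperature with a neutral work-up guards against ionisation of this electron-rich alcohol and over-reduction through the quinone methide.

**Step 6**
Reactants: 9 2,4-dihydroxybenzaldehyde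
Product: 10 2-hydroxy-4-(triisopropylsilyloxy)benzaldehyde
Conditions: TIPSCl, imidazole, CH2Cl2, 0 °C
Reagents that add atoms: triisopropylsilyl chloride, CC(C)[Si](Cl)(C(C)C)C(C)C
Why: Silylation is regioselective for the 4-hydroxyl because the 2-hydroxyl is hydrogen-bonded to the aldehyde and less acidic, and the triisopropylsilyl ether is chosen over smaller silyl ethers for its stability to amine bases and heat in steps 7 to 10.

**Step 7**
Reactants: 10 2-hydroxy-4-(triisopropylsilyloxy)benzaldehyde; 11 3-chloro-3-methylbut-1-yne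
Product: 12 2-[(2-methylbut-3-yn-2-yl)oxy]-4-(triisopropylsilyloxy)benzaldehyde
Conditions: DBU, CuCl2·2H2O (1 mol %), MeCN, 0 °C → rt
Reagents that add atoms: none
Why: Copper-catalysed O-propargylation of phenols with tertiary propargyl chlorides (via a copper acetylide/allenylidene electrophile) etherifies even hindered hydroxyls at low temperature, here the only free one.

**Step 8**
Reactants: 12 2-[(2-methylbut-3-yn-2-yl)oxy]-4-(triisopropylsilyloxy)benzaldehyde
Product: 14 2,2-dimethyl-5-(triisopropylsilyloxy)-2H-chromene-8-carbaldehyde, via allenyl phenol 13 (not isolated)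
Conditions: PhNEt2, 185 °C
Reagents that add atoms: none
Why: The aryl propargyl ether undergoes the aromatic propargyl Claisen rearrangement to C3 (the only free ortho carbon), and the allenyl phenol closes by 1,5-hydrogen shift and oxa-6π electrocyclisation to the 2,2-dimethyl-2H-chromene whose ring oxygen is the former 2-hydroxyl oxygen.

**Step 9**
Reactants: 14 2,2-dimethyl-5-(triisopropylsilyloxy)-2H-chromene-8-carbaldehyde
Product: 16 (E)-3-[2,2-dimethyl-5-(triisopropylsilyloxy)-2H-chromen-8-yl]prop-2-enoic acid, via arylidenemalonic acid 15 (not isolated)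
Conditions: CH2(CO2H)2, pyridine, piperidine (cat.), 85 °C
Reagents that add atoms: malonic acid, OC(=O)CC(=O)O
Why: The Knoevenagel–Doebner condensation with malonic acid followed by decarboxylation in pyridine gives the (E)-cinnamic acid under conditions (amine base, no hydroxide) that an aryl triisopropylsilyl ether tolerates.

**Step 10**
Reactants: 16 (E)-3-[2,2-dimethyl-5-(triisopropylsilyloxy)-2H-chromen-8-yl]prop-2-enoic acid
Product: 19 methyl N-{(E)-2-[2,2-dimethyl-5-(triisopropylsilyloxy)-2H-chromen-8-yl]ethenyl}carbamate, via acyl azide 17 (not isolated), via isocyanate 18 (not isolated)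
Conditions: (PhO)2P(O)N3, Et3N, toluene, rt; then 90 °C; then MeOH, 65 °C
Reagents that add atoms: diphenylphosphoryl azide, [N-]=[N+]=NP(=O)(Oc1ccccc1)Oc1ccccc1; methanol, CO
Why: The Curtius rearrangement of the cinnamoyl azide proceeds with retention of the (E)-alkene geometry and methanol adds to the styryl isocyanate, the standard entry to (E)-enecarbamates.

**Step 11**
Reactants: 8 2-(hydroxymethyl)-3,5-dimethoxy-4-(3-methylbut-2-en-1-yl)phenol; 19 methyl N-{(E)-2-[2,2-dimethyl-5-(triisopropylsilyloxy)-2H-chromen-8-yl]ethenyl}carbamate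
Product: 21 methyl N-{(2S,3R)-3-[2,2-dimethyl-5-(triisopropylsilyloxy)-2H-chromen-8-yl]-5,7-dimethoxy-6-(3-methylbut-2-en-1-yl)-3,4-dihydro-2H-chromen-2-yl}carbamate (2,3-trans), via ortho-quinone methide 20 (not isolated)
Conditions: 3,3'-bis(2,4,6-triisopropylphenyl)-1,1'-binaphthyl-2,2'-diyl hydrogen phosphate (10 mol %, of the handedness that delivers 3R), 19 (1.3 equiv), 3 Å MS, CH2Cl2, 0 °C, slow addition of 8
Reagents that add atoms: none
Why: The phosphoric acid dehydrates 8, whose methoxy groups ortho and para to the benzylic carbon stabilise the developing cation, to ortho-quinone methide 20, which stays hydrogen-bonded to the catalyst through its carbonyl oxygen while the phosphoryl oxygen holds the carbamate N–H of 19. The aryl-bearing alkene carbon of 19 then attacks the methide carbon (C3–C4) and the quinone oxygen closes on the nitrogen-bearing carbon (O1–C2) in a concerted but asynchronous inverse-electron-demand hetero-Diels–Alder reaction, the closest known type being the chiral phosphoric acid-catalysed [4+2] cycloaddition of in situ ortho-quinone methides with enecarbamates and enamides. Ring C closes as a six-membered ring by this [4+2] mode, which in the stepwise limit is a 6-exo-trig attack of the phenol oxygen on the N-acyliminium carbon. C3 is set by the chiral phosphate, which exposes one face of the bound (E)-enecarbamate to the methide carbon, and C2 follows from suprafacial addition to the (E)-alkene (2,3-trans) and is erased later. The step needs the C3-to-C4 regiochemistry, secured by the match of the nucleophilic beta-carbon of the enecarbamate with the electrophilic methide carbon, and face selectivity at C3, secured by the two-point hydrogen bonding of the carbamate N–H and the quinone methide oxygen to the catalyst. Slow addition of 8 to an excess of 19 over molecular sieves keeps the quinone methide from condensing with itself and the enecarbamate from hydrolysis.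

**Step 12**
Reactants: 21 methyl N-{(2S,3R)-3-[2,2-dimethyl-5-(triisopropylsilyloxy)-2H-chromen-8-yl]-5,7-dimethoxy-6-(3-methylbut-2-en-1-yl)-3,4-dihydro-2H-chromen-2-yl}carbamate
Product: 23 2-{(2R)-2-[2,2-dimethyl-5-(triisopropylsilyloxy)-2H-chromen-8-yl]-3-hydroxypropyl}-3,5-dimethoxy-4-(3-methylbut-2-en-1-yl)phenol, via lactol 22 (not isolated)
Conditions: 1 M HCl, THF, 0 °C → rt; then NaHCO3 (to pH 8), NaBH4, EtOH, 0 °C
Reagents that add atoms: water, O
Why: Aqueous acid hydrolyses the N-acyl N,O-acetal to the lactol (a chroman-2-ol) with loss of methyl carbamate, and borohydride then reduces the ring-opened aldehyde tautomer faster than it can enolise, so C3 is carried through unchanged.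

**Step 13**
Reactants: 23 2-{(2R)-2-[2,2-dimethyl-5-(triisopropylsilyloxy)-2H-chromen-8-yl]-3-hydroxypropyl}-3,5-dimethoxy-4-(3-methylbut-2-en-1-yl)phenol
Product: 24 ({8-[(3R)-5,7-dimethoxy-6-(3-methylbut-2-en-1-yl)-3,4-dihydro-2H-chromen-3-yl]-2,2-dimethyl-2H-chromen-5-yl}oxy)triisopropylsilane
Conditions: PPh3, DIAD, THF, 0 °C → rt
Reagents that add atoms: none
Why: The intramolecular Mitsunobu etherification of the phenol with the activated primary alcohol (6-exo-tet) re-forms ring C, the standard closure of isoflavans, and does not touch C3.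

**Step 14**
Reactants: 24 ({8-[(3R)-5,7-dimethoxy-6-(3-methylbut-2-en-1-yl)-3,4-dihydro-2H-chromen-3-yl]-2,2-dimethyl-2H-chromen-5-yl}oxy)triisopropylsilane
Product: 25 kanzonol I, 8-[(3R)-5,7-dimethoxy-6-(3-methylbut-2-en-1-yl)-3,4-dihydro-2H-chromen-3-yl]-2,2-dimethyl-2H-chromen-5-ol
Conditions: Bu4NF, THF, 0 °C
Reagents that add atoms: none
Why: Fluoride cleaves the aryl triisopropylsilyl ether under conditions harmless to the prenyl group, the chromene and the C3 stereocentre.

**Compound list**
1 | 3,5-dimethoxyphenol | COc1cc(O)cc(OC)c1 | starting material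
2 | (3,5-dimethoxyphenoxy)triisopropylsilane | COc1cc(O[Si](C(C)C)(C(C)C)C(C)C)cc(OC)c1 | intermediate
3 | prenyl bromide (1-bromo-3-methylbut-2-ene) | CC(C)=CCBr | starting material
4 | [2,6-dimethoxy-4-(triisopropylsilyloxy)phenyl]lithium (formed in the flask in step 2) | [Li]c1c(OC)cc(O[Si](C(C)C)(C(C)C)C(C)C)cc1OC | intermediate
5 | [3,5-dimethoxy-4-(3-methylbut-2-en-1-yl)phenoxy]triisopropylsilane | COc1cc(O[Si](C(C)C)(C(C)C)C(C)C)cc(OC)c1CC=C(C)C | intermediate
6 | 3,5-dimethoxy-4-(3-methylbut-2-en-1-yl)phenol | COc1cc(O)cc(OC)c1CC=C(C)C | intermediate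
7 | 6-hydroxy-2,4-dimethoxy-3-(3-methylbut-2-en-1-yl)benzaldehyde | COc1cc(O)c(C=O)c(OC)c1CC=C(C)C | intermediate
8 | 2-(hydroxymethyl)-3,5-dimethoxy-4-(3-methylbut-2-en-1-yl)phenol | COc1cc(O)c(CO)c(OC)c1CC=C(C)C | intermediate
9 | 2,4-dihydroxybenzaldehyde | O=Cc1ccc(O)cc1O | starting material
10 | 2-hydroxy-4-(triisopropylsilyloxy)benzaldehyde | O=Cc1ccc(O[Si](C(C)C)(C(C)C)C(C)C)cc1O | intermediate
11 | 3-chloro-3-methylbut-1-yne | C#CC(C)(C)Cl | starting material
12 | 2-[(2-methylbut-3-yn-2-yl)oxy]-4-(triisopropylsilyloxy)benzaldehyde | C#CC(C)(C)Oc1cc(O[Si](C(C)C)(C(C)C)C(C)C)ccc1C=O | intermediate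
13 | 2-hydroxy-3-(3-methylbuta-1,2-dien-1-yl)-4-(triisopropylsilyloxy)benzaldehyde (allenyl phenol, formed in the flask in step 8) | CC(C)=C=Cc1c(O)c(C=O)ccc1O[Si](C(C)C)(C(C)C)C(C)C | intermediate
14 | 2,2-dimethyl-5-(triisopropylsilyloxy)-2H-chromene-8-carbaldehyde | O=Cc1ccc(O[Si](C(C)C)(C(C)C)C(C)C)c2c1OC(C)(C)C=C2 | intermediate
15 | 2-{[2,2-dimethyl-5-(triisopropylsilyloxy)-2H-chromen-8-yl]methylidene}propanedioic acid (formed in the flask in step 9) | OC(=O)C(=Cc1ccc(O[Si](C(C)C)(C(C)C)C(C)C)c2c1OC(C)(C)C=C2)C(=O)O | intermediate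
16 | (E)-3-[2,2-dimethyl-5-(triisopropylsilyloxy)-2H-chromen-8-yl]prop-2-enoic acid | OC(=O)/C=C/c1ccc(O[Si](C(C)C)(C(C)C)C(C)C)c2c1OC(C)(C)C=C2 | intermediate
17 | (E)-3-[2,2-dimethyl-5-(triisopropylsilyloxy)-2H-chromen-8-yl]prop-2-enoyl azide (formed in the flask in step 10) | [N-]=[N+]=NC(=O)/C=C/c1ccc(O[Si](C(C)C)(C(C)C)C(C)C)c2c1OC(C)(C)C=C2 | intermediate
18 | 8-[(E)-2-isocyanatoethenyl]-2,2-dimethyl-5-(triisopropylsilyloxy)-2H-chromene (formed in the flask in step 10) | O=C=N/C=C/c1ccc(O[Si](C(C)C)(C(C)C)C(C)C)c2c1OC(C)(C)C=C2 | intermediate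
19 | methyl N-{(E)-2-[2,2-dimethyl-5-(triisopropylsilyloxy)-2H-chromen-8-yl]ethenyl}carbamate | COC(=O)N/C=C/c1ccc(O[Si](C(C)C)(C(C)C)C(C)C)c2c1OC(C)(C)C=C2 | intermediate
20 | 3,5-dimethoxy-4-(3-methylbut-2-en-1-yl)-6-methylidenecyclohexa-2,4-dien-1-one (ortho-quinone methide, formed in the flask in step 11) | C=C1C(OC)=C(CC=C(C)C)C(OC)=CC1=O | intermediate
21 | methyl N-{(2S,3R)-3-[2,2-dimethyl-5-(triisopropylsilyloxy)-2H-chromen-8-yl]-5,7-dimethoxy-6-(3-methylbut-2-en-1-yl)-3,4-dihydro-2H-chromen-2-yl}carbamate | COc1cc2c(c(OC)c1CC=C(C)C)C[C@H](c1ccc(O[Si](C(C)C)(C(C)C)C(C)C)c3c1OC(C)(C)C=C3)[C@@H](NC(=O)OC)O2 | intermediate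
22 | (3R)-3-[2,2-dimethyl-5-(triisopropylsilyloxy)-2H-chromen-8-yl]-5,7-dimethoxy-6-(3-methylbut-2-en-1-yl)-3,4-dihydro-2H-chromen-2-ol (lactol, both C2 epimers, formed in the flask in step 12) | COc1cc2c(c(OC)c1CC=C(C)C)C[C@H](c1ccc(O[Si](C(C)C)(C(C)C)C(C)C)c3c1OC(C)(C)C=C3)C(O)O2 | intermediate
23 | 2-{(2R)-2-[2,2-dimethyl-5-(triisopropylsilyloxy)-2H-chromen-8-yl]-3-hydroxypropyl}-3,5-dimethoxy-4-(3-methylbut-2-en-1-yl)phenol | COc1cc(O)c(c(OC)c1CC=C(C)C)C[C@H](c1ccc(O[Si](C(C)C)(C(C)C)C(C)C)c2c1OC(C)(C)C=C2)CO | intermediate
24 | ({8-[(3R)-5,7-dimethoxy-6-(3-methylbut-2-en-1-yl)-3,4-dihydro-2H-chromen-3-yl]-2,2-dimethyl-2H-chromen-5-yl}oxy)triisopropylsilane | COc1cc2c(c(OC)c1CC=C(C)C)C[C@H](c1ccc(O[Si](C(C)C)(C(C)C)C(C)C)c3c1OC(C)(C)C=C3)CO2 | intermediate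
25 | kanzonol I, 8-[(3R)-5,7-dimethoxy-6-(3-methylbut-2-en-1-yl)-3,4-dihydro-2H-chromen-3-yl]-2,2-dimethyl-2H-chromen-5-ol | COc1cc2c(c(OC)c1CC=C(C)C)C[C@H](c1ccc(O)c3c1OC(C)(C)C=C3)CO2 | target

**Totals**
Total step count: 14.
Longest linear sequence: 9 steps (steps 1 to 5 or steps 6 to 10, then steps 11 to 14).

**Steps most likely to fail**

Step 11. Three things may go wrong:
- Face discrimination at C3 may be weak, because the only stereocentre formed lies on the dienophile carbon and the unsubstituted methide gives the catalyst little to hold.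
- The electron-rich quinone methide may condense with itself or with 8.
- The acid may scramble the alkene geometry of 19 or hydrolyse it.

The fallback sets out from 19 and 8 and returns at 22. Enecarbamate 19 would be hydrolysed with aqueous oxalic acid in THF to [2,2-dimethyl-5-(triisopropylsilyloxy)-2H-chromen-8-yl]acetaldehyde F1. F1 would then be joined to 8 under enamine catalysis by (R)-2-[diphenyl(trimethylsilyloxy)methyl]pyrrolidine with benzoic acid as co-catalyst in toluene. This aminocatalytic [4+2] reaction of an aldehyde with an ortho-quinone methide forms the same C3–C4 and O1–C2 bonds. The silyloxydiphenylmethyl group shields one face of the enamine, and on the usual shielding model the (R)-amine should give 3R. The product is lactol 22 directly, which enters the borohydride stage of step 12, so no aminal has to be hydrolysed.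

Step 12. C3 may epimerise, in acid through iminium–enecarbamate tautomerism and in base through enolisation of the ring-opened alpha-aryl aldehyde before hydride arrives. Methyl carbamate may also be eliminated to give the achiral 4H-chromene. The fallback sets out from 21 and returns at 24. Compound 21 would be hydrolysed alone in a buffered two-phase medium and lactol 22 isolated. Compound 22 would then be deoxygenated with Et3SiH and BF3·OEt2 in CH2Cl2 at −78 °C (ionic hydrogenation of a chroman-2-ol through the aryl oxocarbenium ion). This gives 24 without exposing the open aldehyde to base and without diol 23 or the Mitsunobu closure. The fallback of step 11 also reaches 22 without aqueous acid.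

Step 7. Etherification of the hydrogen-bonded, hindered 2-hydroxyl by a tertiary propargyl electrophile may stall, and the amine base may strip or shift the silyl group. The fallback sets out from 10 and returns at 14, replacing steps 7 and 8. Compound 10 would be condensed with 3-methylbut-2-enal in the presence of PhB(OH)2 and acetic acid in toluene at reflux with removal of water. The sequence is ortho-specific C-alkylation at C3, dehydration to the quinone methide and oxa-6π electrocyclisation. Only the 2-hydroxyl is free, so the chromene can form only between O2 and C3.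

**Further compounds**
F1 | step 11 | [2,2-dimethyl-5-(triisopropylsilyloxy)-2H-chromen-8-yl]acetaldehyde | O=CCc1ccc(O[Si](C(C)C)(C(C)C)C(C)C)c2c1OC(C)(C)C=C2
F0 | step 12 | none | none
F0 | step 7 | none | none
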